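**Plan** (labdane numbering, C1–C20)

- Cuts: last the C3 acetate and the C13=C14 enoate (olefination of a C13 methyl ketone); then, together, the ring-fusion bond C5–C10 and the ring B alkene C7=C8, which opens both rings to one acyclic chain running from C7 to C8.
- Enabling feature: C10 is a quaternary ring-fusion carbon bearing a methyl (C20), so it can be reached as a tertiary radical by H-atom transfer to a C10=C20 1,1-disubstituted alkene. C5 lies β to C7, so a C5=C6–C7HO enal is its acceptor. C8 of the trisubstituted ring B alkene carries C17, which at ester level (with a phosphonate on C8) makes C8 an olefinating carbanion for C7.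
- Forward order: ring A closes first (6-exo attack of the C10 radical on C5), ring B second in the same flask (Horner–Wadsworth–Emmons, C8 onto C7); C17 is then taken from ester to methyl.
- Chain assembly: (S)-limonene gives C1, C8–C13, C16, C17, C20 (isopropenyl becomes C1/C10/C20; the cleaved ring becomes the C8–C17 and C11–C13/C16 arms). Ethylene oxide gives C2–C3; 1,1-dimethylallene gives C4, C5, C18, C19; crotonaldehyde gives C6, C7; phosphonoacetate gives C14, C15.
- Stereochemistry: C9 from limonene; C3 from catalyst-controlled reverse prenylation; C5 and C10 from the chair transition state of the radical closure (C3–O equatorial, new C10 methyl axial), giving the trans-decalin; 13E from the side-chain olefination.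

Key step: step 9

Remark: in step 2 the SEGPHOS antipode is the one whose catalyst delivers the 3S carbinol; the sense of induction is taken from the closed transition-state model of this catalyst class and has not been checked against a reported example.

**Step 1**
Reactants: 1 (S)-(−)-limonene; 2 ethylene oxide
Product: 3 4-[(1S)-4-methylcyclohex-3-en-1-yl]pent-4-en-1-ol
Conditions: n-BuLi, TMEDA, hexane, rt; then 2, THF, −78 → 0 °C
Reagents that add atoms: none
Why: Allylic metalation of the isopropenyl methyl gives a symmetric 2-substituted allyllithium whose SN2 opening of the epoxide adds C2–C3, leaving the limonene stereocentre (future C9) untouched.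

**Step 2**
Reactants: 3 the primary alcohol; 4 1,1-dimethylallene
Product: 5 (4S)-3,3-dimethyl-7-[(1S)-4-methylcyclohex-3-en-1-yl]octa-1,7-dien-4-ol
Conditions: [Ir(cod)Cl]2 (cat.), SEGPHOS (antipode for 3S), 4-chloro-3-nitrobenzoic acid, Cs2CO3, THF, 60 °C
Reagents that add atoms: none
Why: Iridium-catalysed transfer-hydrogenative carbonyl reverse prenylation at the alcohol oxidation level (alcohol dehydrogenation, allene hydrometalation, addition of the prenyl–iridium species through its dimethyl-substituted carbon) should set C3 as S by catalyst control, the remote C9 centre having no influence.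

**Step 3**
Reactants: 5 the homoallylic alcohol
Product: 6 tert-butyldimethylsilyl ether of 5
Conditions: TBSOTf, 2,6-lutidine, CH2Cl2, −78 → 0 °C
Reagents that add atoms: tert-butyldimethylsilyl trifluoromethanesulfonate, CC(C)(C)[Si](C)(C)OS(=O)(=O)C(F)(F)F
Why: Silyl triflate silylation of the hindered secondary alcohol gives an ether that should survive the amide base, hydride and chromium oxidant used later.

**Step 4**
Reactants: 6 the silyl ether
Product: 8 (3S)-3-[(5S)-5-(tert-butyldimethylsilyloxy)-6,6-dimethylocta-1,7-dien-2-yl]-6-oxoheptanal, via ring epoxide 7 (not isolated)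
Conditions: m-CPBA (1.0 equiv), NaHCO3, CH2Cl2, −20 °C; then H5IO6, THF/H2O, 0 °C
Reagents that add atoms: m-chloroperoxybenzoic acid, OOC(=O)c1cccc(Cl)c1; water, O
Why: Prilezhaev epoxidation should pick the most electron-rich, trisubstituted ring alkene over the 1,1-disubstituted and the hindered monosubstituted ones, and periodic acid cleaves the epoxide through the diol to the aldehyde arm (C8–C17) and the methyl ketone arm (C11–C13, C16).

**Step 5**
Reactants: 8 the keto aldehyde
Product: 9 methyl (3S)-3-[(5S)-5-(tert-butyldimethylsilyloxy)-6,6-dimethylocta-1,7-dien-2-yl]-6-oxoheptanoate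
Conditions: (C5H5NH)2Cr2O7, MeOH, DMF, rt
Reagents that add atoms: methanol, CO
Why: Dichromate oxidation of the methanol hemiacetal of the aldehyde should give the methyl ester directly, the ketone, alkenes and silyl ether being inert.

**Step 6**
Reactants: 9 the keto ester
Product: 10 methyl (3S)-3-[(5S)-5-(tert-butyldimethylsilyloxy)-6,6-dimethylocta-1,7-dien-2-yl]-5-(2-methyl-1,3-dioxolan-2-yl)pentanoate
Conditions: (TMSOCH2)2, TMSOTf (cat.), CH2Cl2, −78 °C
Reagents that add atoms: 1,2-bis(trimethylsilyloxy)ethane, C[Si](C)(C)OCCO[Si](C)(C)C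
Why: Silyl-triflate-catalysed aprotic ketalisation masks the C13 ketone, which would otherwise be enolised in step 7 and attacked by the C10 radical or the C8 phosphonate carbanion (five-ring closure) in step 9.

**Step 7**
Reactants: 10 the dioxolane ester
Product: 12 C8 diethyl phosphonate of 10 (methyl 2-(diethoxyphosphoryl)pentanoate; C8 epimers), via C8 phosphonite 11 (not isolated)
Conditions: LiN(i-Pr)2, THF, −78 °C; ClP(OEt)2; then H2O2 (aq.), 0 °C
Reagents that add atoms: diethyl chlorophosphite, CCOP(Cl)OCC; hydrogen peroxide, OO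
Why: Ester enolate C-phosphinylation with a chlorophosphite (the soft trivalent phosphorus is attacked at carbon, not oxygen) followed by P-oxidation should give the α-phosphono ester, whose new C8 centre is erased in step 9.

**Step 8**
Reactants: 12 the vinyl phosphonate; 13 (E)-crotonaldehyde
Product: 14 acyclic (E)-enal: methyl 2-(diethoxyphosphoryl)-3-[(5S,7E)-5-(tert-butyldimethylsilyloxy)-6,6-dimethyl-9-oxonona-1,7-dien-2-yl]-5-(2-methyl-1,3-dioxolan-2-yl)pentanoate
Conditions: 13 (excess), second-generation Hoveyda–Grubbs catalyst RuCl2(H2IMes)(=CH-C6H4-2-O-i-Pr), CH2Cl2, 40 °C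
Reagents that add atoms: none
Why: Olefin cross-metathesis of the monosubstituted alkene with the enal partner should give the (E)-enal, the 1,1-disubstituted alkene being too hindered and too slow towards an electron-poor partner.

**Step 9**
Reactants: 14 the acyclic enal phosphonate
Product: 16 methyl 3β-(tert-butyldimethylsilyloxy)-13,13-(ethylenedioxy)-14,15-dinorlabd-7-en-17-oate, via ring A aldehyde 15 (not isolated)
Conditions: Fe(acac)3, PhSiH3, EtOH/(CH2OH)2, 60 °C, 0.005 M; then LiCl, DBU, rt
Reagents that add atoms: none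
Why: Hydrogen-atom transfer from the iron hydride formed from Fe(acac)3 and PhSiH3 to the C10=C20 alkene gives the tertiary C10 radical, which adds 6-exo-trig to C5 of the (E)-enal (intramolecular Giese addition, ring A); reduction and protonation of the α-formyl radical give aldehyde 15, and the base then added to the same flask turns the C8 phosphonoacetate into its carbanion, which closes ring B on the C7 aldehyde by a six-membered intramolecular Horner–Wadsworth–Emmons olefination that fixes C7=C8 as the endocyclic alkene. The closest known reaction types are metal-hydride HAT radical conjugate cyclisations onto unsaturated aldehydes that build methyl-bearing quaternary ring-fusion carbons, and conjugate-addition/HWE annulations to cyclohexene-1-carboxylates. C5 and C10 should be set in a chair transition state with the C3 silyl ether equatorial, the enal arm equatorial on C5 and the small new methyl (not the C9 arm) axial on C10 against the axial C4 methyl, which places H5 trans to the C10 methyl and cis-1,3 to the C3 oxygen's hydrogen, i.e. the trans-decalin once ring B closes. C9 (from limonene) is not touched and the C8 epimer mixture is destroyed in the olefination. Chemoselectivity rests on the hydride reacting only with the electron-rich 1,1-disubstituted alkene, on the dioxolane keeping C13 out of reach of both the radical and the carbanion, and on the base being added only after ring A exists, at high dilution.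

**Step 10**
Reactants: 16 the bicyclic enoate
Product: 17 3β-(tert-butyldimethylsilyloxy)-13,13-(ethylenedioxy)-14,15-dinorlabd-7-en-17-ol
Conditions: i-Bu2AlH, CH2Cl2, −78 °C
Reagents that add atoms: none
Why: 1,2-Reduction of the α,β-unsaturated ester by the dialkylaluminium hydride should give the primary allylic alcohol without touching ketal or silyl ether.

**Step 11**
Reactants: 17 the allylic alcohol
Product: 19 3β-(tert-butyldimethylsilyloxy)-13,13-(ethylenedioxy)-14,15-dinorlabd-7-ene, via allylic mesylate 18 (not isolated)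
Conditions: MsCl, Et3N, CH2Cl2, −20 °C; then LiEt3BH, THF, 0 °C
Reagents that add atoms: none
Why: Sulfonylation and direct SN2 hydride displacement of the primary allylic mesylate should turn C17 into the C8 methyl without allylic transposition.

**Step 12**
Reactants: 19 the protected dinorlabdene
Product: 20 3β-hydroxy-14,15-dinorlabd-7-en-13-one
Conditions: HF (aq.), MeCN, rt
Reagents that add atoms: water, O
Why: Aqueous acidic fluoride should hydrolyse the dioxolane and cleave the hindered silyl ether in one operation under conditions too mild to protonate the trisubstituted C7=C8 alkene.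

**Step 13**
Reactants: 20 the hydroxy ketone; 21 triethyl phosphonoacetate
Product: 23 3β-hydroxylabda-7,13E-dien-15-oic acid, via ethyl ester 22 (not isolated)
Conditions: 21, NaH, THF, reflux; then LiOH, H2O/EtOH, 60 °C; HCl work-up
Reagents that add atoms: lithium hydroxide, [Li+].[OH-]
Why: Horner–Wadsworth–Emmons olefination of the methyl ketone should favour the E enoate (ester anti to the larger chain) and saponification in the same flask frees the acid, any minor Z isomer being removed by chromatography.

**Step 14**
Reactants: 23 the hydroxy acid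
Product: 24 3β-acetoxylabda-7,13E-dien-15-oic acid (CNP0264606.2)
Conditions: Ac2O, pyridine, DMAP, rt; then H2O
Reagents that add atoms: acetic anhydride, CC(=O)OC(C)=O
Why: DMAP-catalysed acylation of the equatorial 3β-alcohol gives the acetate, and the mixed anhydride formed at C15 is hydrolysed on aqueous work-up.

**Compound list**

1 | (S)-(−)-limonene | CC1=CC[C@H](CC1)C(C)=C | starting material
2 | ethylene oxide | C1CO1 | starting material
3 | 4-[(1S)-4-methylcyclohex-3-en-1-yl]pent-4-en-1-ol | CC1=CC[C@H](CC1)C(=C)CCCO | intermediate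
4 | 1,1-dimethylallene (3-methylbuta-1,2-diene) | CC(C)=C=C | starting material
5 | (4S)-3,3-dimethyl-7-[(1S)-4-methylcyclohex-3-en-1-yl]octa-1,7-dien-4-ol | CC1=CC[C@H](CC1)C(=C)CC[C@H](O)C(C)(C)C=C | intermediate
6 | tert-butyldimethylsilyl ether of 5 | CC1=CC[C@H](CC1)C(=C)CC[C@H](O[Si](C)(C)C(C)(C)C)C(C)(C)C=C | intermediate
7 | 1,2-epoxide of the ring alkene of 6 (epoxide diastereomers) | CC12CC[C@@H](CC1O2)C(=C)CC[C@H](O[Si](C)(C)C(C)(C)C)C(C)(C)C=C | intermediate
8 | (3S)-3-[(5S)-5-(tert-butyldimethylsilyloxy)-6,6-dimethylocta-1,7-dien-2-yl]-6-oxoheptanal | CC(=O)CC[C@@H](CC=O)C(=C)CC[C@H](O[Si](C)(C)C(C)(C)C)C(C)(C)C=C | intermediate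
9 | methyl (3S)-3-[(5S)-5-(tert-butyldimethylsilyloxy)-6,6-dimethylocta-1,7-dien-2-yl]-6-oxoheptanoate | CC(=O)CC[C@@H](CC(=O)OC)C(=C)CC[C@H](O[Si](C)(C)C(C)(C)C)C(C)(C)C=C | intermediate
10 | methyl (3S)-3-[(5S)-5-(tert-butyldimethylsilyloxy)-6,6-dimethylocta-1,7-dien-2-yl]-5-(2-methyl-1,3-dioxolan-2-yl)pentanoate | CC1(CC[C@@H](CC(=O)OC)C(=C)CC[C@H](O[Si](C)(C)C(C)(C)C)C(C)(C)C=C)OCCO1 | intermediate
11 | 2-(diethoxyphosphanyl) derivative of 10 (phosphonite on C8, C8 epimers) | CC1(CC[C@@H](C(C(=O)OC)P(OCC)OCC)C(=C)CC[C@H](O[Si](C)(C)C(C)(C)C)C(C)(C)C=C)OCCO1 | intermediate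
12 | 2-(diethoxyphosphoryl) derivative of 10 (phosphonate on C8, C8 epimers; C3 and C9 as in 10) | CC1(CC[C@@H](C(C(=O)OC)P(=O)(OCC)OCC)C(=C)CC[C@H](O[Si](C)(C)C(C)(C)C)C(C)(C)C=C)OCCO1 | intermediate
13 | (E)-crotonaldehyde | C/C=C/C=O | starting material
14 | acyclic (E)-enal phosphonate (12 with the vinyl group extended to CH=CH–CHO) | CC1(CC[C@@H](C(C(=O)OC)P(=O)(OCC)OCC)C(=C)CC[C@H](O[Si](C)(C)C(C)(C)C)C(C)(C)/C=C/C=O)OCCO1 | intermediate
15 | ring A aldehyde: cyclohexane C1–C5/C10 with 3β-OTBS, 4,4-dimethyl, 10β-methyl, CH2CHO on C5 (H5 α) and the phosphonoacetate/dioxolane arm on C10 | O=CC[C@H]1C(C)(C)[C@@H](O[Si](C)(C)C(C)(C)C)CC[C@]1(C)[C@@H](CCC2(C)OCCO2)C(C(=O)OC)P(=O)(OCC)OCC | intermediate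
16 | methyl 3β-(tert-butyldimethylsilyloxy)-13,13-(ethylenedioxy)-14,15-dinorlabd-7-en-17-oate | CC(C)(C)[Si](C)(C)O[C@H]1CC[C@]2(C)[C@@H](CCC3(C)OCCO3)C(C(=O)OC)=CC[C@H]2C1(C)C | intermediate
17 | 3β-(tert-butyldimethylsilyloxy)-13,13-(ethylenedioxy)-14,15-dinorlabd-7-en-17-ol | CC(C)(C)[Si](C)(C)O[C@H]1CC[C@]2(C)[C@@H](CCC3(C)OCCO3)C(CO)=CC[C@H]2C1(C)C | intermediate
18 | 17-methanesulfonate of 17 | CC(C)(C)[Si](C)(C)O[C@H]1CC[C@]2(C)[C@@H](CCC3(C)OCCO3)C(COS(C)(=O)=O)=CC[C@H]2C1(C)C | intermediate
19 | 3β-(tert-butyldimethylsilyloxy)-13,13-(ethylenedioxy)-14,15-dinorlabd-7-ene | CC(C)(C)[Si](C)(C)O[C@H]1CC[C@]2(C)[C@@H](CCC3(C)OCCO3)C(C)=CC[C@H]2C1(C)C | intermediate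
20 | 3β-hydroxy-14,15-dinorlabd-7-en-13-one | O[C@H]1CC[C@]2(C)[C@@H](CCC(C)=O)C(C)=CC[C@H]2C1(C)C | intermediate
21 | triethyl phosphonoacetate | CCOC(=O)CP(=O)(OCC)OCC | starting material
22 | ethyl 3β-hydroxylabda-7,13E-dien-15-oate | O[C@H]1CC[C@]2(C)[C@@H](CC/C(C)=C/C(=O)OCC)C(C)=CC[C@H]2C1(C)C | intermediate
23 | 3β-hydroxylabda-7,13E-dien-15-oic acid | O[C@H]1CC[C@]2(C)[C@@H](CC/C(C)=C/C(=O)O)C(C)=CC[C@H]2C1(C)C | intermediate
24 | 3β-acetoxylabda-7,13E-dien-15-oic acid (CNP0264606.2) | CC(=O)O[C@H]1CC[C@]2(C)[C@@H](CC/C(C)=C/C(=O)O)C(C)=CC[C@H]2C1(C)C | target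

**Step count and risks**

Total steps: 14. Longest linear sequence: 14 (from 1).

Steps most likely to fail:

1. Step 9. The tertiary C10 radical may be reduced by the iron hydride before the hindered 6-exo closure onto C5 (simple hydrogenation of the alkene), the chair preference may be too weak and give some cis-fused material, or residual silane may reduce the freed C7 aldehyde once base is added. The fallback sets out from 12 and returns at 16. Markovnikov hydrochlorination of the 1,1-disubstituted alkene of 12 (Co(BF4)2·6H2O, salen-type ligand, PhSiH3, TsCl, EtOH) should give the C10 tertiary chloride F1. Cross-metathesis with 13 as in step 8 should give the chloro enal F2. Slow addition of Bu3SnH/AIBN in benzene at 80 °C (chain reaction at low hydride concentration, which favours cyclisation over reduction) should give aldehyde 15, now isolated. LiCl/DBU in MeCN then closes ring B to 16 in a separate step.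

2. Step 8. The vinyl group next to the quaternary C4 and the silyloxy-bearing C3 may turn over too slowly, or the 1,1-disubstituted alkene may be drawn into metathesis as well. The fallback sets out from 12 and returns at 14. Linear hydroformylation of the monosubstituted alkene (Rh(acac)(CO)2, Xantphos, CO/H2) should give the saturated aldehyde F3, in which C6 is kept and C7 comes from CO. Enamine-catalysed α-selenenylation (N-(phenylseleno)phthalimide, pyrrolidine cat.) should give the α-phenylseleno aldehyde F4, and H2O2 oxidation with syn-elimination of the selenoxide should give 14.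

3. Step 13. Geometric control in the olefination of a methyl ketone may be incomplete, leaving the Z isomer mixed with the E isomer. The fallback sets out from 19 and returns at 23. PPTS in wet acetone should remove only the dioxolane to give the silyl-protected methyl ketone F5. LiN(i-Pr)2 then ClP(O)(OEt)2 should give the terminal enol phosphate F6, and more LiN(i-Pr)2 in the same flask eliminates it to the terminal alkyne F7. Negishi carboalumination (Me3Al, Cp2ZrCl2, CH2Cl2), then n-BuLi and CO2, should give the silyl-protected (E)-acid F8 stereospecifically; the new C13 methyl comes from Me3Al and C15 from CO2. Aqueous HF in MeCN then gives 23.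

**Further compounds**

F1 | step 9 | C10 tertiary chloride of 12 (C10 epimers) | CC1(CC[C@@H](C(C(=O)OC)P(=O)(OCC)OCC)C(C)(Cl)CC[C@H](O[Si](C)(C)C(C)(C)C)C(C)(C)C=C)OCCO1
F2 | step 9 | chloro enal (F1 with the vinyl group extended to (E)-CH=CH–CHO) | CC1(CC[C@@H](C(C(=O)OC)P(=O)(OCC)OCC)C(C)(Cl)CC[C@H](O[Si](C)(C)C(C)(C)C)C(C)(C)/C=C/C=O)OCCO1
F3 | step 8 | saturated aldehyde (12 with the vinyl group converted to CH2CH2CHO) | CC1(CC[C@@H](C(C(=O)OC)P(=O)(OCC)OCC)C(=C)CC[C@H](O[Si](C)(C)C(C)(C)C)C(C)(C)CCC=O)OCCO1
F4 | step 8 | α-phenylseleno aldehyde from F3 | CC1(CC[C@@H](C(C(=O)OC)P(=O)(OCC)OCC)C(=C)CC[C@H](O[Si](C)(C)C(C)(C)C)C(C)(C)CC([Se]c2ccccc2)C=O)OCCO1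
F5 | step 13 | 3β-(tert-butyldimethylsilyloxy)-14,15-dinorlabd-7-en-13-one | CC(C)(C)[Si](C)(C)O[C@H]1CC[C@]2(C)[C@@H](CCC(C)=O)C(C)=CC[C@H]2C1(C)C
F6 | step 13 | terminal enol diethyl phosphate of F5 | CC(C)(C)[Si](C)(C)O[C@H]1CC[C@]2(C)[C@@H](CCC(=C)OP(=O)(OCC)OCC)C(C)=CC[C@H]2C1(C)C
F7 | step 13 | terminal alkyne from F5 (but-3-ynyl side chain on C9) | CC(C)(C)[Si](C)(C)O[C@H]1CC[C@]2(C)[C@@H](CCC#C)C(C)=CC[C@H]2C1(C)C
F8 | step 13 | 3β-(tert-butyldimethylsilyloxy)labda-7,13E-dien-15-oic acid | CC(C)(C)[Si](C)(C)O[C@H]1CC[C@]2(C)[C@@H](CC/C(C)=C/C(=O)O)C(C)=CC[C@H]2C1(C)C
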